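A curve that goes flat tempts one to blame an equilibrium or a dying catalyst before counting anything, so I counted first.

| flask | starting material | second substrate | coupling partner | free catalyst | remark | time |
|---|---|---|---|---|---|---|
| south-east | 0.20 M (in portions, 2) | 0.20 M | 0.12 M | 2 mM | run made earlier; portions every 6.0 s |  |
| flask | 0.20 M (in portions, 2) | 0.100 M | 0.120 M | 2.0 mM | the portions of starting material follow each other after 6.0 s, the first at the start | 40 min |

south-east run (percent of the starting material charged)

| time / min | starting material / % | target / % |
|---|---|---|
| 0.500 | 89.2 | 10.1 |
| 1.50 | 77.5 | 18.4 |
| 3.00 | 77.2 | 24.1 |
| 4.00 | 75.5 | 26.8 |
| 6.00 | 74.8 | 22.6 |
| 8.00 | 77.0 | 25.6 |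

(each reading ± 1 percentage point)

- what was read earlier has a scatter of 1 percentage point, one standard deviation

* part of the starting material gone at 40 min
* the target standing at 40 min, as a percentage of the starting material charged

In the south-east run the target read about 24.8 % of the starting material from 3.00 min on, which is 24.8 turnovers per catalyst charged. My first estimate was that the catalyst lasts that count, which put the new flask at the same fraction. My objection was that the south-east readings give starting material and target but no form of the catalyst, so they could not tell me that this count was a lifetime. Held against the coupling partner, the same count says the target took 41.3 % of that charge. If the second substrate competes for the coupling partner, the rest costs 35.2 % of the second substrate's charge, which that charge allows, and the stall could then be the end of the coupling partner's charge, though the south-east readings do not include coupling partner and cannot test this.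

So I carried one number: the odds of target against the other use of coupling partner, per unit ratio of starting material to second substrate charged. This selectivity factor came to 0.703 from the south-east run. The new flask has twice that charge ratio, so the target should take 58.4 % of the coupling partner, or 35.1 % of the starting material. My second objection was drift: the new flask would lose 49.9 % of its second substrate against 35.1 % of its starting material, so the ratio climbs and my figure sits on the low side. I committed to about 35.1 % for both answers, since the south-east readings of starting material and target from 3.00 min on summed to about 101 % of the charge.

The forecast differed from my reckoning: 17 % gone (12 % to 26 %) and 16 % target (11 % to 25 %), with the remark “I weight the lower cases”.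

The new flask gave 36.2 % gone and 36.1 % target.

    starting material + free catalyst ⇌ catalyst intermediate A (K = 2.80 M⁻¹, k = 20.0 M⁻¹ s⁻¹)
    coupling partner + catalyst intermediate A → free catalyst + target (k = 26.0 M⁻¹ s⁻¹)
    second substrate + free catalyst ⇌ catalyst intermediate B (K = 5.30 M⁻¹, k = 41.0 M⁻¹ s⁻¹)
    coupling partner + catalyst intermediate B → free catalyst + second product (k = 18.0 M⁻¹ s⁻¹)
    second substrate + catalyst intermediate B → spent catalyst (k = 0.0640 M⁻¹ s⁻¹)

In the new flask the half-life of coupling partner by the target-making step was 1.1 min at 0.687 min, short against 40 min, and the flask ended with 0 % of this limiting reagent against 64 % of starting material. In the new flask at 40.0 min, target to second product stood at 1.51, where the selectivity factor times that flask's charge ratio gave 1.41.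

A neighbour flask with 0.030 M of coupling partner keeps the same charge ratio, so the same factor gives 8.77 % target. The computed result there is 8.84 %.

All runs are simulated with constants of no real substance.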